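**Strategy.** The cut is made through ring B, not through the diaryl ether. The C1′ carboxyl, C2′ aryloxy, C4′ methyl and C6′ oxygen of ring B match a 2-pyrone (C3 ester, C4 aryloxy, C6 methyl) plus the two carbons of a ketene acetal. Heating the 4-aryloxypyrone with 1,1-dimethoxyethene should form C4′–C5′ and C1′–C6′ and expel CO2 and methanol. This leaves the whole hindered diaryl ether in one operation. The pyrone comes from addition–elimination of the fully substituted ring-A phenol on a 4-chloropyrone. The chlorine of that phenol is purchased already flanked by two oxygens. A single BCl3 treatment then releases the target.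

Key step: step 10

Remark on stereochemistry: the target has no stereocentre and no configurationally stable axis, so it is achiral and no enantiomer has to be made. The only stereocentres on the way are the two bridgeheads of a transient, racemic cycloadduct.

Remark on ring A: an electrophilic chlorination would enter para to the methoxy group, next to the ester. For that reason the route starts from 3-chloro-2,4-dihydroxybenzaldehyde, which is taken as a catalogue chemical.

**Step 1**
Reactants: 1 3-chloro-2,4-dihydroxybenzaldehyde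
Product: 2 4-(benzyloxy)-3-chloro-2-hydroxybenzaldehyde
Conditions: BnBr (1.05 equiv), KHCO3, MeCN, 60 °C
Reagents that add atoms: benzyl bromide, BrCc1ccccc1
Why: Williamson etherification in which bicarbonate ionises only the more acidic 4-OH (para to CHO, ortho to Cl), while the 2-OH stays locked in its hydrogen bond to the formyl group.

**Step 2**
Reactants: 2 4-(benzyloxy)-3-chloro-2-hydroxybenzaldehyde
Product: 3 4-(benzyloxy)-3-chloro-2-methoxybenzaldehyde
Conditions: MeI, K2CO3, DMF, rt
Reagents that add atoms: iodomethane, CI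
Why: Williamson O-methylation with carbonate in a dipolar aprotic solvent breaks the chelate and caps the only remaining hydroxyl.

**Step 3**
Reactants: 3 4-(benzyloxy)-3-chloro-2-methoxybenzaldehyde
Product: 5 4-(benzyloxy)-3-chloro-2-methoxyphenol, via aryl formate 4 (not isolated)
Conditions: mCPBA, CH2Cl2, 0 °C → rt; NaHCO3 wash; then K2CO3 (cat.), MeOH, rt
Reagents that add atoms: mCPBA, O=C(OO)c1cccc(Cl)c1
Why: Baeyer–Villiger oxidation in which the aryl group, enriched by ortho-OMe and para-OBn, migrates in preference to hydride, followed by mild methanolysis of the formate.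

**Step 4**
Reactants: 5 4-(benzyloxy)-3-chloro-2-methoxyphenol
Product: 7 5-(benzyloxy)-4-chloro-2-hydroxy-3-methoxybenzaldehyde, via salicyl alcohol 6 (not isolated)
Conditions: MgCl2, Et3N, (CH2O)n, MeCN, reflux; aq. HCl work-up
Reagents that add atoms: paraformaldehyde (reacts as formaldehyde), C=O
Why: Casnati–Skattebøl ortho-formylation delivers formaldehyde inside the magnesium phenoxide complex, so carbon enters only at the one free ortho position and not at C5, which a free electrophile would prefer, and a second formaldehyde oxidises the benzylic alkoxide by hydride transfer.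

**Step 5**
Reactants: 7 5-(benzyloxy)-4-chloro-2-hydroxy-3-methoxybenzaldehyde
Product: 8 5-(benzyloxy)-4-chloro-2-hydroxy-3-methoxybenzoic acid
Conditions: NaClO2, H2NSO3H, THF/H2O, 0 °C
Reagents that add atoms: sodium chlorite, [Na+].[O-]Cl=O
Why: Lindgren–Pinnick chlorite oxidation is a method suited to phenolic aldehydes, and sulfamic acid removes HOCl before it can chlorinate or oxidise the p-alkoxyphenol.

**Step 6**
Reactants: 8 5-(benzyloxy)-4-chloro-2-hydroxy-3-methoxybenzoic acid
Product: 9 methyl 5-(benzyloxy)-4-chloro-2-hydroxy-3-methoxybenzoate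
Conditions: MeI, KHCO3, DMF, rt
Reagents that add atoms: iodomethane, CI
Why: SN2 alkylation of the carboxylate, with bicarbonate too weak to ionise the chelated, doubly flanked phenol, which therefore stays free.

**Step 7**
Reactants: 10 dibenzyl malonate; 11 diketene
Product: 13 benzyl 4-hydroxy-6-methyl-2-oxo-2H-pyran-3-carboxylate, via acetoacetylmalonate 12 (not isolated)
Conditions: NaH, THF, 0 °C; 11, 0 °C → reflux; aq. HCl
Reagents that add atoms: none
Why: The sodiomalonate is C-acetoacetylated by ring opening of diketene and the ketone enolate oxygen then lactonises onto one benzyl ester, the established malonate–diketene route to 3-alkoxycarbonyl-4-hydroxy-6-methyl-2-pyrones.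

**Step 8**
Reactants: 13 benzyl 4-hydroxy-6-methyl-2-oxo-2H-pyran-3-carboxylate
Product: 14 benzyl 4-chloro-6-methyl-2-oxo-2H-pyran-3-carboxylate
Conditions: (COCl)2, DMF (cat.), CH2Cl2, 0 °C → rt; used crude
Reagents that add atoms: oxalyl chloride, O=C(Cl)C(=O)Cl
Why: Vilsmeier-type deoxychlorination of a vinylogous acid, as practised on 2-acyl-1,3-diones and 4-hydroxycoumarin-3-carboxylates, is mild enough to spare the benzyl ester.

**Step 9**
Reactants: 9 methyl 5-(benzyloxy)-4-chloro-2-hydroxy-3-methoxybenzoate; 14 benzyl 4-chloro-6-methyl-2-oxo-2H-pyran-3-carboxylate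
Product: 15 benzyl 4-[4-(benzyloxy)-3-chloro-2-methoxy-6-(methoxycarbonyl)phenoxy]-6-methyl-2-oxo-2H-pyran-3-carboxylate
Conditions: K2CO3, MeCN, 0 °C → rt
Reagents that add atoms: none
Why: Vinylic addition–elimination at C4 of a β-chloro alkylidene-malonate-type acceptor is known for phenols with 4-halo-2-pyrones and 4-chlorocoumarins, so the crowded C–O bond is made at a highly electrophilic non-aromatic carbon.

**Step 10**
Reactants: 15 benzyl 4-[4-(benzyloxy)-3-chloro-2-methoxy-6-(methoxycarbonyl)phenoxy]-6-methyl-2-oxo-2H-pyran-3-carboxylate; 16 1,1-dimethoxyethene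
Product: 19 benzyl 2-[4-(benzyloxy)-3-chloro-2-methoxy-6-(methoxycarbonyl)phenoxy]-6-methoxy-4-methylbenzoate, via bridged lactone 17 (not isolated), via dimethoxycyclohexadiene 18 (not isolated)
Conditions: 16 (8 equiv), 4 Å MS, toluene, 110 °C, base-washed sealed tube
Reagents that add atoms: none
Why: This is the inverse-electron-demand Diels–Alder reaction of a 3-alkoxycarbonyl-2-pyrone with a ketene acetal, the known benzannulation that turns such pyrones, 6-alkyl ones included, into o-alkoxybenzoates. The CH2 terminus of 16, which carries the large HOMO coefficient, bonds to pyrone C6, the vinylogous acceptor carbon of the lactone and ester carbonyls, while the acetal carbon bonds to C3 in a concerted but strongly asynchronous (at the limit zwitterionic) [4+2]. Ring B is thus closed by an intermolecular cycloaddition that lays a two-carbon bridge across C3 and C6 to give bridged lactone 17; retro-[4+2] loss of CO2 opens it to diene 18, and 1,2-elimination of methanol makes the ring aromatic. No stereocentre survives, since the two bridgeheads of 17 form as a racemate and both become sp2. The step needs regioselectivity (OMe beside the ester, CH beside the methyl), which the C3 ester secures by polarising the diene towards C6, and site selectivity for C6 over the second acceptor carbon C4, which is shielded by the di-ortho-substituted aryloxy group and deactivated by its oxygen lone pair. Excess 16 and the sieves take up the liberated methanol so that it cannot displace the aryloxide from unreacted 15.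

**Step 11**
Reactants: 19 benzyl 2-[4-(benzyloxy)-3-chloro-2-methoxy-6-(methoxycarbonyl)phenoxy]-6-methoxy-4-methylbenzoate
Product: 20 2-[3-chloro-4-hydroxy-2-methoxy-6-(methoxycarbonyl)phenoxy]-6-hydroxy-4-methylbenzoic acid
Conditions: BCl3, C6HMe5, CH2Cl2, −78 → 0 °C; aq. work-up
Reagents that add atoms: none
Why: In this Lewis-acid dealkylation BCl3 ionises both benzylic C–O bonds (the cation is trapped by pentamethylbenzene in a Friedel–Crafts reaction) and, held in a six-membered chelate by the ring-B carbonyl, removes only the ortho methyl ether, while the ring-A methoxy has no carbonyl neighbour and the methyl ester is inert at this temperature.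

**Compound list**
1 | 3-chloro-2,4-dihydroxybenzaldehyde | O=Cc1ccc(O)c(Cl)c1O | starting material
2 | 4-(benzyloxy)-3-chloro-2-hydroxybenzaldehyde | O=Cc1ccc(OCc2ccccc2)c(Cl)c1O | intermediate
3 | 4-(benzyloxy)-3-chloro-2-methoxybenzaldehyde | O=Cc1ccc(OCc2ccccc2)c(Cl)c1OC | intermediate
4 | 4-(benzyloxy)-3-chloro-2-methoxyphenyl formate (not isolated) | O=COc1ccc(OCc2ccccc2)c(Cl)c1OC | intermediate
5 | 4-(benzyloxy)-3-chloro-2-methoxyphenol | Oc1ccc(OCc2ccccc2)c(Cl)c1OC | intermediate
6 | 4-(benzyloxy)-3-chloro-6-(hydroxymethyl)-2-methoxyphenol (magnesium salt in the flask, not isolated) | OCc1cc(OCc2ccccc2)c(Cl)c(OC)c1O | intermediate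
7 | 5-(benzyloxy)-4-chloro-2-hydroxy-3-methoxybenzaldehyde | O=Cc1cc(OCc2ccccc2)c(Cl)c(OC)c1O | intermediate
8 | 5-(benzyloxy)-4-chloro-2-hydroxy-3-methoxybenzoic acid | O=C(O)c1cc(OCc2ccccc2)c(Cl)c(OC)c1O | intermediate
9 | methyl 5-(benzyloxy)-4-chloro-2-hydroxy-3-methoxybenzoate | COC(=O)c1cc(OCc2ccccc2)c(Cl)c(OC)c1O | intermediate
10 | dibenzyl malonate | O=C(CC(=O)OCc1ccccc1)OCc1ccccc1 | starting material
11 | diketene (4-methylideneoxetan-2-one) | C=C1CC(=O)O1 | starting material
12 | dibenzyl 2-(3-oxobutanoyl)malonate (sodium enolate in the flask, not isolated) | CC(=O)CC(=O)C(C(=O)OCc1ccccc1)C(=O)OCc1ccccc1 | intermediate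
13 | benzyl 4-hydroxy-6-methyl-2-oxo-2H-pyran-3-carboxylate | CC1=CC(O)=C(C(=O)OCc2ccccc2)C(=O)O1 | intermediate
14 | benzyl 4-chloro-6-methyl-2-oxo-2H-pyran-3-carboxylate | CC1=CC(Cl)=C(C(=O)OCc2ccccc2)C(=O)O1 | intermediate
15 | benzyl 4-[4-(benzyloxy)-3-chloro-2-methoxy-6-(methoxycarbonyl)phenoxy]-6-methyl-2-oxo-2H-pyran-3-carboxylate | COC(=O)c1cc(OCc2ccccc2)c(Cl)c(OC)c1OC1=C(C(=O)OCc2ccccc2)C(=O)OC(C)=C1 | intermediate
16 | 1,1-dimethoxyethene | C=C(OC)OC | starting material
17 | benzyl 5-[4-(benzyloxy)-3-chloro-2-methoxy-6-(methoxycarbonyl)phenoxy]-8,8-dimethoxy-1-methyl-3-oxo-2-oxabicyclo[2.2.2]oct-5-ene-4-carboxylate (racemic, one enantiomer drawn, not isolated) | COC(=O)c1cc(OCc2ccccc2)c(Cl)c(OC)c1OC3=C[C@]4(C)CC(OC)(OC)[C@@]3(C(=O)OCc5ccccc5)C(=O)O4 | intermediate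
18 | benzyl 2-[4-(benzyloxy)-3-chloro-2-methoxy-6-(methoxycarbonyl)phenoxy]-6,6-dimethoxy-4-methylcyclohexa-1,3-diene-1-carboxylate (not isolated) | COC(=O)c1cc(OCc2ccccc2)c(Cl)c(OC)c1OC3=C(C(=O)OCc4ccccc4)C(OC)(OC)CC(C)=C3 | intermediate
19 | benzyl 2-[4-(benzyloxy)-3-chloro-2-methoxy-6-(methoxycarbonyl)phenoxy]-6-methoxy-4-methylbenzoate | COC(=O)c1cc(OCc2ccccc2)c(Cl)c(OC)c1Oc1cc(C)cc(OC)c1C(=O)OCc1ccccc1 | intermediate
20 | 2-[3-chloro-4-hydroxy-2-methoxy-6-(methoxycarbonyl)phenoxy]-6-hydroxy-4-methylbenzoic acid (achiral) | COC(=O)c1cc(O)c(Cl)c(OC)c1Oc1cc(C)cc(O)c1C(=O)O | target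

**Total step count:** 11.
**Longest linear sequence:** 9 (steps 1–6, 9, 10, 11). The pyrone branch has two steps (7, 8).

**Steps most likely to fail**

**Step 10.** The aryloxy donor at C4 may raise the diene LUMO so far that polymerisation of the ketene acetal outruns cycloaddition. The acetal may also add at C4 and expel the ring-A phenoxide.

The fallback gives up the benzannulation for a classical ether synthesis. It sets out from 9 and comes back at 20.
- Commercial 3-fluoro-5-methylanisole is lithiated between fluorine and methoxy (n-BuLi, THF, −78 °C) and quenched with DMF to give 2-fluoro-6-methoxy-4-methylbenzaldehyde F1.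
- Nucleophilic aromatic substitution of its aldehyde-activated fluoride by the potassium salt of 9 (K2CO3, DMF, 110 °C) should give methyl 5-(benzyloxy)-4-chloro-2-(2-formyl-3-methoxy-5-methylphenoxy)-3-methoxybenzoate F2.
- Chlorite oxidation (NaClO2, NaH2PO4, 2-methyl-2-butene) gives 2-[4-(benzyloxy)-3-chloro-2-methoxy-6-(methoxycarbonyl)phenoxy]-6-methoxy-4-methylbenzoic acid F3.
- F3 needs no benzyl ester. Under the conditions of step 11 it loses its benzyl ether and its chelated methyl ether to give 20.

**Step 9.** Attack of the hindered, hydrogen-bonded phenoxide may be slow enough that hydrolysis, ring opening or deprotonation at the 6-methyl group consumes the moisture-sensitive chloride first.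

The fallback brings in the C3 carboxyl only after the ether bond. It sets out from 9 and comes back at 15.
- Commercial 4-hydroxy-6-methyl-2-pyrone under Vilsmeier–Haack conditions (POCl3, DMF) gives the isolable 4-chloro-6-methyl-2-oxo-2H-pyran-3-carbaldehyde F4. Its C4 stands next to a smaller and more strongly withdrawing group.
- Addition–elimination with 9 (K2CO3, MeCN) should give methyl 5-(benzyloxy)-4-chloro-2-[(3-formyl-6-methyl-2-oxo-2H-pyran-4-yl)oxy]-3-methoxybenzoate F5.
- Chlorite oxidation gives 4-[4-(benzyloxy)-3-chloro-2-methoxy-6-(methoxycarbonyl)phenoxy]-6-methyl-2-oxo-2H-pyran-3-carboxylic acid F6.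
- BnBr with KHCO3 in DMF then gives 15.

**Step 11.** At the temperature that chelation-assisted demethylation requires, the crowded ring-A methyl ether may also be lost, or the benzyl ester may be cleaved incompletely.

The fallback removes the need for any demethylation. It sets out from 15 and comes back at 20.
- Commercial bromoacetaldehyde diethyl acetal is transacetalised with benzyl alcohol (TsOH cat., ethanol distilled off) to 2-bromo-1,1-bis(benzyloxy)ethane F7.
- Dehydrobromination with KOtBu gives 1,1-bis(benzyloxy)ethene F8.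
- Cycloaddition of F8 with 15 under the conditions of step 10 should give benzyl 2-(benzyloxy)-6-[4-(benzyloxy)-3-chloro-2-methoxy-6-(methoxycarbonyl)phenoxy]-4-methylbenzoate F9.
- BCl3 with pentamethylbenzene cleaves the three benzylic C–O bonds of F9 at low temperature, where no methyl ether reacts, and this gives 20.

**Further compounds**
F1 | step 10 | 2-fluoro-6-methoxy-4-methylbenzaldehyde | COc1cc(C)cc(F)c1C=O
F2 | step 10 | methyl 5-(benzyloxy)-4-chloro-2-(2-formyl-3-methoxy-5-methylphenoxy)-3-methoxybenzoate | COC(=O)c1cc(OCc2ccccc2)c(Cl)c(OC)c1Oc1cc(C)cc(OC)c1C=O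
F3 | step 10 | 2-[4-(benzyloxy)-3-chloro-2-methoxy-6-(methoxycarbonyl)phenoxy]-6-methoxy-4-methylbenzoic acid | COC(=O)c1cc(OCc2ccccc2)c(Cl)c(OC)c1Oc1cc(C)cc(OC)c1C(=O)O
F4 | step 9 | 4-chloro-6-methyl-2-oxo-2H-pyran-3-carbaldehyde | CC1=CC(Cl)=C(C=O)C(=O)O1
F5 | step 9 | methyl 5-(benzyloxy)-4-chloro-2-[(3-formyl-6-methyl-2-oxo-2H-pyran-4-yl)oxy]-3-methoxybenzoate | COC(=O)c1cc(OCc2ccccc2)c(Cl)c(OC)c1OC1=C(C=O)C(=O)OC(C)=C1
F6 | step 9 | 4-[4-(benzyloxy)-3-chloro-2-methoxy-6-(methoxycarbonyl)phenoxy]-6-methyl-2-oxo-2H-pyran-3-carboxylic acid | COC(=O)c1cc(OCc2ccccc2)c(Cl)c(OC)c1OC1=C(C(=O)O)C(=O)OC(C)=C1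
F7 | step 11 | 2-bromo-1,1-bis(benzyloxy)ethane | BrCC(OCc1ccccc1)OCc1ccccc1
F8 | step 11 | 1,1-bis(benzyloxy)ethene | C=C(OCc1ccccc1)OCc1ccccc1
F9 | step 11 | benzyl 2-(benzyloxy)-6-[4-(benzyloxy)-3-chloro-2-methoxy-6-(methoxycarbonyl)phenoxy]-4-methylbenzoate | COC(=O)c1cc(OCc2ccccc2)c(Cl)c(OC)c1Oc1cc(C)cc(OCc2ccccc2)c1C(=O)OCc1ccccc1
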